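**Retrosynthetic overview**

1. Target ⇐ protected lactone by one acid step (C14 diethyl acetal → CHO, C15 OTBS → OH).
2. Rings ⇐ open-chain bromo-enal. Ring A (ten-membered carbocycle) closes first at C6–C7, the bond germacrene A synthase forms from farnesyl diphosphate, by addition of a C13-metallated 2-(methoxycarbonyl)allyl unit to the C6 enal. Ring B (lactone) then closes from O6 onto C12, as in costunolide biosynthesis. C8 is the only stereochemical input and sets C6 and C7.
3. Bromo-enal ⇐ dialdehyde + methyl acrylate (Morita–Baylis–Hillman at C7, then SN2' bromination).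
4. Chain ⇐ C3–C4 B-alkyl Suzuki coupling of a (Z)-iodide (from but-2-yne-1,4-diol; sets C4=C5) with a dienyl acetal ⇐ one-pot vinylcopper / propiolaldehyde acetal / (R)-glycidyl ether coupling (sets C1=C10, brings C8).

Assumption: the SMILES is taken literally, i.e. 6R,7S,8R with a cis-fused 12,6-lactone (H6/H7 cis) and both ring olefins cis within the ring (1(10)E,4E by CIP because C14 and C15 are oxygenated).
Atom labels C1–C15 are germacrane numbers of the target (C12 lactone carbonyl, C13 exocyclic methylene, C14 aldehyde carbon, C15 hydroxymethyl carbon).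

**Route**

Step 1
Reactants: 1 but-2-yne-1,4-diol
Product: 2 4-[(tert-butyldimethylsilyl)oxy]but-2-yn-1-ol
Conditions: TBSCl (1 equiv), imidazole, DMF, 0 °C to rt; 1 in threefold excess
Reagents that add atoms: tert-butyldimethylsilyl chloride, CC(C)(C)[Si](C)(C)Cl
Why: Monosilylation of a symmetrical diol used in excess (silyl ether formation with imidazole) reliably gives the mono-TBS ether, which distinguishes the later C15 oxygen (silylated) from the C6 oxygen (free).

Step 2
Reactants: 2 4-[(tert-butyldimethylsilyl)oxy]but-2-yn-1-ol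
Product: 4 (2Z)-4-[(tert-butyldimethylsilyl)oxy]-3-iodobut-2-en-1-ol, via cyclic vinylalanate 3 (not isolated)
Conditions: NaAlH2(OCH2CH2OMe)2 (1.1 equiv), THF, 0 °C to rt; then I2, −78 to 0 °C
Reagents that add atoms: iodine, II
Why: Hydroxyl-directed trans-hydroalumination of the propargylic alcohol (Corey-type Red-Al reduction) puts aluminium on the carbon remote from the free hydroxyl within a five-membered alanate and iodinolysis with retention gives the (Z)-iodide in which iodine is cis to the CH2OH carbon, which later fixes C3 cis to C6 across C4=C5.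

Step 3
Reactants: 5 (S)-glycidol
Product: 6 triethyl{[(2R)-oxiran-2-yl]methoxy}silane
Conditions: Et3SiCl, imidazole, CH2Cl2, 0 °C
Reagents that add atoms: chlorotriethylsilane, CC[Si](Cl)(CC)CC
Why: Silylation of the primary alcohol leaves the stereocentre untouched and the descriptor changes from S to R only because the CIP ranking of the two CH2 groups is reversed.

Step 4
Reactants: 7 vinylmagnesium bromide, 8 3,3-diethoxyprop-1-yne, 6 triethyl{[(2R)-oxiran-2-yl]methoxy}silane
Product: 11 (2R,4E)-4-(diethoxymethyl)-1-[(triethylsilyl)oxy]hepta-4,6-dien-2-ol, via vinylcopper 9 (not isolated), via dienylcopper 10 (not isolated)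
Conditions: CuBr·SMe2, Et2O/THF/Me2S, −45 °C; 8, −45 to −25 °C; then 6, BF3·OEt2, −78 to −40 °C; aq. NH4Cl/NH3
Reagents that add atoms: none
Why: Syn-carbocupration of the propargylic acetal (Normant–Alexakis carbocupration) delivers the vinyl group to the terminal carbon and copper to the acetal-bearing carbon and the BF3-promoted opening of the epoxide at its CH2 terminus occurs with retention at the alkenyl carbon, so C9 ends cis to C2 and the acetal carbon trans to C2, while C8 keeps the configuration of 6.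

Step 5
Reactants: 11 (2R,4E)-4-(diethoxymethyl)-1-[(triethylsilyl)oxy]hepta-4,6-dien-2-ol, 12 3-methylbutanoyl chloride
Product: 13 (2R,4E)-4-(diethoxymethyl)-1-[(triethylsilyl)oxy]hepta-4,6-dien-2-yl 3-methylbutanoate
Conditions: pyridine, DMAP (cat.), CH2Cl2, 0 °C to rt
Reagents that add atoms: none
Why: DMAP-catalysed acylation of the secondary alcohol with the acid chloride is routine esterification and installs the C8 isovalerate early without touching the stereocentre.

Step 6
Reactants: 13 (2R,4E)-4-(diethoxymethyl)-1-[(triethylsilyl)oxy]hepta-4,6-dien-2-yl 3-methylbutanoate, 4 (2Z)-4-[(tert-butyldimethylsilyl)oxy]-3-iodobut-2-en-1-ol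
Product: 15 (2R,4E,8E)-4-(diethoxymethyl)-8-{[(tert-butyldimethylsilyl)oxy]methyl}-10-hydroxy-1-[(triethylsilyl)oxy]deca-4,8-dien-2-yl 3-methylbutanoate, via B-alkyl-9-BBN borane 14 (not isolated)
Conditions: 9-BBN (1.05 equiv), THF, 0 °C to rt; then 4, Pd(dppf)Cl2 (5 mol %), AsPh3, Cs2CO3, DMF/THF/H2O, rt
Reagents that add atoms: none
Why: 9-BBN hydroborates only the terminal double bond of the diene with boron on C3 and the B-alkyl Suzuki–Miyaura coupling proceeds with retention at the alkenyl iodide, so C3 is cis to C6 and the free allylic hydroxyl, ester, acetal and silyl ethers are tolerated.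

Step 7
Reactants: 15 (2R,4E,8E)-4-(diethoxymethyl)-8-{[(tert-butyldimethylsilyl)oxy]methyl}-10-hydroxy-1-[(triethylsilyl)oxy]deca-4,8-dien-2-yl 3-methylbutanoate
Product: 16 (2R,4E,8E)-4-(diethoxymethyl)-8-{[(tert-butyldimethylsilyl)oxy]methyl}-1,10-dioxodeca-4,8-dien-2-yl 3-methylbutanoate
Conditions: (COCl)2, DMSO, CH2Cl2, −78 to −40 °C; then i-Pr2NEt, −78 to 0 °C; used crude
Reagents that add atoms: none
Why: Swern oxidation converts the allylic alcohol into the enal and, under the same activated-DMSO conditions, cleaves and oxidises the primary triethylsilyl ether directly while the TBS ether survives, so a free C7 hydroxyl next to the C8 ester (and with it acyl migration) never arises and the hindered base at low temperature preserves C8 and the enal geometry.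

Step 8
Reactants: 16 (2R,4E,8E)-4-(diethoxymethyl)-8-{[(tert-butyldimethylsilyl)oxy]methyl}-1,10-dioxodeca-4,8-dien-2-yl 3-methylbutanoate, 17 methyl acrylate
Product: 18 methyl (3RS,4R,6E,10E)-6-(diethoxymethyl)-10-{[(tert-butyldimethylsilyl)oxy]methyl}-3-hydroxy-2-methylidene-4-(3-methylbutanoyloxy)-12-oxododeca-6,10-dienoate
Conditions: DABCO (1 equiv), methyl acrylate (excess, neat), MeOH (cat.), rt
Reagents that add atoms: none
Why: In the Morita–Baylis–Hillman reaction the DABCO–acrylate zwitterion adds to the strongly electrophilic α-acyloxy aldehyde and leaves the β,β-disubstituted enal untouched, and the new C7 carbinol centre needs no control because it is erased in step 9.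

Step 9
Reactants: 18 methyl (3RS,4R,6E,10E)-6-(diethoxymethyl)-10-{[(tert-butyldimethylsilyl)oxy]methyl}-3-hydroxy-2-methylidene-4-(3-methylbutanoyloxy)-12-oxododeca-6,10-dienoate
Product: 19 methyl (2Z,4R,6E,10E)-2-(bromomethyl)-6-(diethoxymethyl)-10-{[(tert-butyldimethylsilyl)oxy]methyl}-4-(3-methylbutanoyloxy)-12-oxododeca-2,6,10-trienoate
Conditions: NBS, Me2S, CH2Cl2, 0 °C to rt
Reagents that add atoms: N-bromosuccinimide, O=C1CCC(=O)N1Br
Why: Corey–Kim-type activation of the allylic alcohol followed by SN2' attack of bromide gives the thermodynamically preferred trisubstituted olefin with C8 cis to CH2Br (2Z) under neutral conditions that spare the acetal, the enal and the ester.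

Step 10
Reactants: 19 methyl (2Z,4R,6E,10E)-2-(bromomethyl)-6-(diethoxymethyl)-10-{[(tert-butyldimethylsilyl)oxy]methyl}-4-(3-methylbutanoyloxy)-12-oxododeca-2,6,10-trienoate
Product: 22 (3aS,4R,6E,10E,11aR)-6-(diethoxymethyl)-10-{[(tert-butyldimethylsilyl)oxy]methyl}-3-methylidene-2-oxo-2,3,3a,4,5,8,9,11a-octahydrocyclodeca[b]furan-4-yl 3-methylbutanoate, via allylchromium dichloride 20 (not isolated), via ring-closed chromium alkoxide 21 (not isolated)
Conditions: CrCl2 (6 equiv), THF, slow addition of 19 over 10 h (final 2 mM), rt then 40 °C; aq. NH4Cl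
Reagents that add atoms: none
Why: Intramolecular Nozaki–Hiyama–Kishi (Barbier-type) allylation in which the allylchromium adds through its γ-carbon C7 to the C6 aldehyde in a closed chair transition state, the C8-cis (Z) allyl geometry giving the syn adduct (H6 and H7 cis) and allylic 1,3-strain holding H8 in the olefin plane so that the tethered aldehyde can reach C7 only on the face carrying C9 (anti to the C8–O bond), which translates 8R into 6R,7S, after which the cis-placed chromium alkoxide closes onto the methyl ester to give the α-methylene lactone.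

Step 11
Reactants: 22 (3aS,4R,6E,10E,11aR)-6-(diethoxymethyl)-10-{[(tert-butyldimethylsilyl)oxy]methyl}-3-methylidene-2-oxo-2,3,3a,4,5,8,9,11a-octahydrocyclodeca[b]furan-4-yl 3-methylbutanoate
Product: 23 (3aS,4R,6E,10E,11aR)-6-formyl-10-(hydroxymethyl)-3-methylidene-2-oxo-2,3,3a,4,5,8,9,11a-octahydrocyclodeca[b]furan-4-yl 3-methylbutanoate
Conditions: 48% aq. HF, MeCN, 0 °C to rt
Reagents that add atoms: water, O
Why: Aqueous HF hydrolyses the labile α,β-unsaturated diethyl acetal and removes the primary TBS ether (acetal hydrolysis and fluoride-assisted desilylation) without affecting the esters, the lactone, the olefin geometries or the stereocentres.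

**Compound list**

1 | but-2-yne-1,4-diol | OCC#CCO | starting material
2 | 4-[(tert-butyldimethylsilyl)oxy]but-2-yn-1-ol | OCC#CCO[Si](C)(C)C(C)(C)C | intermediate
3 | cyclic vinylalanate: sodium 2,2-bis(2-methoxyethoxy)-3-{[(tert-butyldimethylsilyl)oxy]methyl}-2,5-dihydro-1,2-oxaluminol-2-uide | [Na+].COCCO[Al-]1(OCCOC)OCC=C1CO[Si](C)(C)C(C)(C)C | intermediate
4 | (2Z)-4-[(tert-butyldimethylsilyl)oxy]-3-iodobut-2-en-1-ol | OC/C=C(\I)CO[Si](C)(C)C(C)(C)C | intermediate
5 | (S)-glycidol, (2S)-oxiran-2-ylmethanol | OC[C@H]1CO1 | starting material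
6 | triethyl{[(2R)-oxiran-2-yl]methoxy}silane | CC[Si](CC)(CC)OC[C@H]1CO1 | intermediate
7 | vinylmagnesium bromide | C=C[Mg]Br | starting material
8 | 3,3-diethoxyprop-1-yne | C#CC(OCC)OCC | starting material
9 | vinylcopper (MgBr2 complex) | C=C[Cu] | intermediate
10 | dienylcopper: [(1Z)-1-(diethoxymethyl)buta-1,3-dien-1-yl]copper | C=C/C=C(\[Cu])C(OCC)OCC | intermediate
11 | (2R,4E)-4-(diethoxymethyl)-1-[(triethylsilyl)oxy]hepta-4,6-dien-2-ol | C=C/C=C(\C[C@@H](O)CO[Si](CC)(CC)CC)C(OCC)OCC | intermediate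
12 | 3-methylbutanoyl chloride (isovaleryl chloride) | CC(C)CC(Cl)=O | starting material
13 | (2R,4E)-4-(diethoxymethyl)-1-[(triethylsilyl)oxy]hepta-4,6-dien-2-yl 3-methylbutanoate | C=C/C=C(\C[C@@H](OC(=O)CC(C)C)CO[Si](CC)(CC)CC)C(OCC)OCC | intermediate
14 | B-alkyl-9-BBN borane: 9-[(3E,6R)-4-(diethoxymethyl)-6-(3-methylbutanoyloxy)-7-(triethylsilyloxy)hept-3-en-1-yl]-9-borabicyclo[3.3.1]nonane | B1(CC/C=C(\C[C@@H](OC(=O)CC(C)C)CO[Si](CC)(CC)CC)C(OCC)OCC)C2CCCC1CCC2 | intermediate
15 | (2R,4E,8E)-4-(diethoxymethyl)-8-{[(tert-butyldimethylsilyl)oxy]methyl}-10-hydroxy-1-[(triethylsilyl)oxy]deca-4,8-dien-2-yl 3-methylbutanoate | OC/C=C(\CC/C=C(\C[C@@H](OC(=O)CC(C)C)CO[Si](CC)(CC)CC)C(OCC)OCC)CO[Si](C)(C)C(C)(C)C | intermediate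
16 | (2R,4E,8E)-4-(diethoxymethyl)-8-{[(tert-butyldimethylsilyl)oxy]methyl}-1,10-dioxodeca-4,8-dien-2-yl 3-methylbutanoate | O=C/C=C(\CC/C=C(\C[C@@H](OC(=O)CC(C)C)C=O)C(OCC)OCC)CO[Si](C)(C)C(C)(C)C | intermediate
17 | methyl acrylate | C=CC(=O)OC | starting material
18 | methyl (3RS,4R,6E,10E)-6-(diethoxymethyl)-10-{[(tert-butyldimethylsilyl)oxy]methyl}-3-hydroxy-2-methylidene-4-(3-methylbutanoyloxy)-12-oxododeca-6,10-dienoate | O=C/C=C(\CC/C=C(\C[C@@H](OC(=O)CC(C)C)C(O)C(=C)C(=O)OC)C(OCC)OCC)CO[Si](C)(C)C(C)(C)C | intermediate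
19 | methyl (2Z,4R,6E,10E)-2-(bromomethyl)-6-(diethoxymethyl)-10-{[(tert-butyldimethylsilyl)oxy]methyl}-4-(3-methylbutanoyloxy)-12-oxododeca-2,6,10-trienoate | O=C/C=C(\CC/C=C(\C[C@@H](OC(=O)CC(C)C)/C=C(\CBr)C(=O)OC)C(OCC)OCC)CO[Si](C)(C)C(C)(C)C | intermediate
20 | allylchromium dichloride: 19 with CrCl2 in place of Br on C13 | O=C/C=C(\CC/C=C(\C[C@@H](OC(=O)CC(C)C)/C=C(\C[Cr](Cl)Cl)C(=O)OC)C(OCC)OCC)CO[Si](C)(C)C(C)(C)C | intermediate
21 | ring-closed chromium alkoxide: methyl 2-[(1S,2R,3E,7E,10R)-2-[(dichlorochromio)oxy]-4-{[(tert-butyldimethylsilyl)oxy]methyl}-8-(diethoxymethyl)-10-(3-methylbutanoyloxy)cyclodeca-3,7-dien-1-yl]prop-2-enoate | Cl[Cr](Cl)O[C@@H]1/C=C(/CO[Si](C)(C)C(C)(C)C)CC/C=C(/C(OCC)OCC)C[C@@H](OC(=O)CC(C)C)[C@@H]1C(=C)C(=O)OC | intermediate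
22 | (3aS,4R,6E,10E,11aR)-6-(diethoxymethyl)-10-{[(tert-butyldimethylsilyl)oxy]methyl}-3-methylidene-2-oxo-2,3,3a,4,5,8,9,11a-octahydrocyclodeca[b]furan-4-yl 3-methylbutanoate | C=C1C(=O)O[C@@H]2/C=C(/CO[Si](C)(C)C(C)(C)C)CC/C=C(/C(OCC)OCC)C[C@@H](OC(=O)CC(C)C)[C@H]12 | intermediate
23 | (3aS,4R,6E,10E,11aR)-6-formyl-10-(hydroxymethyl)-3-methylidene-2-oxo-2,3,3a,4,5,8,9,11a-octahydrocyclodeca[b]furan-4-yl 3-methylbutanoate (CNP0345200.7) | C=C1C(=O)O[C@@H]2/C=C(/CO)CC/C=C(/C=O)C[C@@H](OC(=O)CC(C)C)[C@H]12 | target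

**Step count and risks**

Total steps: 11. Longest linear sequence: 9 steps (steps 3 to 11, from (S)-glycidol 5); the iodide arm (steps 1 and 2) joins at step 6.

The three steps most likely to fail:

Step 10 (ring closure). The allylchromium carries the C8 isovalerate in a δ-relationship to the metal and could lose it by reductive 1,4-elimination to a dienoate before the slow ten-membered closure. The facial selectivity and the cis ring fusion rest on a transition-state model with no precedent in the cis,cis series. The fallback sets out from 18 and replaces the reducing metal by boron. Acetylation (Ac2O, pyridine, DMAP) gives the acetate methyl (3RS,4R,6E,10E)-3-acetoxy-6-(diethoxymethyl)-10-{[(tert-butyldimethylsilyl)oxy]methyl}-2-methylidene-4-(3-methylbutanoyloxy)-12-oxododeca-6,10-dienoate F4. Borylation with allylic transposition catalysed by Pd2(dba)3 with B2pin2 in DMF then gives the allylboronate with C8 cis to the CH2Bpin group F5, which cannot eliminate reductively. Heating F5 in toluene (80–100 °C, 2 mM) effects intramolecular allylboration through the same closed chair, and the resulting borate lactonises, so the sequence comes back to the route at 22.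

Step 4 (three-component coupling). The α-acetal alkenylcopper 10 may be too unreactive toward the epoxide, or BF3 may ionise the allylic acetal. The fallback sets out from 10 (made from 7 and 8 as in step 4) and separates the two bond formations. Quenching with I2 gives (3Z)-5,5-diethoxy-4-iodopenta-1,3-diene F1. Iodine–lithium exchange (t-BuLi, 2 equiv, Et2O, −78 °C) gives [1-(diethoxymethyl)buta-1,3-dien-1-yl]lithium F2. F2 opens epoxide 6 at its CH2 terminus on addition of BF3·OEt2 at −78 °C (organolithium/BF3 epoxide opening) and comes back to the route at 11.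

Step 8 (Morita–Baylis–Hillman). Days of exposure to DABCO could epimerise C8 of the α-acyloxy aldehyde, move the isovaleryl group from O8 to the new O7, or isomerise the C4=C5 enal. The fallback sets out from 16 and uses a preformed nucleophile in place of amine catalysis. Hydroalumination of methyl propiolate with i-Bu2AlH in THF/HMPA gives [1-(methoxycarbonyl)ethenyl]bis(2-methylpropyl)alane F3. F3 adds to the α-acyloxy aldehyde of 16 within minutes at −78 °C, and aqueous work-up comes back to the route at 18.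

**Further compounds**

F1 | step 4 | (3Z)-5,5-diethoxy-4-iodopenta-1,3-diene | C=C/C=C(\I)C(OCC)OCC
F2 | step 4 | [1-(diethoxymethyl)buta-1,3-dien-1-yl]lithium (lithium cis to the vinyl group) | C=C/C=C(\[Li])C(OCC)OCC
F3 | step 8 | [1-(methoxycarbonyl)ethenyl]bis(2-methylpropyl)alane | C=C(C(=O)OC)[Al](CC(C)C)CC(C)C
F4 | step 10 | methyl (3RS,4R,6E,10E)-3-acetoxy-6-(diethoxymethyl)-10-{[(tert-butyldimethylsilyl)oxy]methyl}-2-methylidene-4-(3-methylbutanoyloxy)-12-oxododeca-6,10-dienoate | O=C/C=C(\CC/C=C(\C[C@@H](OC(=O)CC(C)C)C(OC(C)=O)C(=C)C(=O)OC)C(OCC)OCC)CO[Si](C)(C)C(C)(C)C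
F5 | step 10 | methyl (4R,6E,10E)-6-(diethoxymethyl)-10-{[(tert-butyldimethylsilyl)oxy]methyl}-4-(3-methylbutanoyloxy)-12-oxo-2-[(4,4,5,5-tetramethyl-1,3,2-dioxaborolan-2-yl)methyl]dodeca-2,6,10-trienoate (C8 cis to CH2Bpin) | O=C/C=C(\CC/C=C(\C[C@@H](OC(=O)CC(C)C)/C=C(\CB1OC(C)(C)C(C)(C)O1)C(=O)OC)C(OCC)OCC)CO[Si](C)(C)C(C)(C)C
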